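At the last samples of the earlier runs, at 3.00 min, the isomer of the product made up 22.2% of isomer plus target, pooled, and I asked how the first samples compared.

| flask | substrate | partner | free catalyst | impurity | remark | time |
|---|---|---|---|---|---|---|
| north-west | 20 mM | 20 mM | 40 µM | 7.3 µM | run made earlier |  |
| west | 20 mM | 45 mM | 40 µM | 7.3 µM | run made earlier |  |
| south | 30 mM | 30 mM | 40 µM | 7.3 µM | run made earlier |  |
| flask | 20 mM | 30.0 mM | 40 µM | 7.3 µM |  | 2.5 min |

| run | time / min | isomer of the product / % | target / % |
|---|---|---|---|
| north-west | 0.417 | 8 | 25 |
| north-west | 1.00 | 12 | 37 |
| north-west | 2.00 | 13 | 49 |
| north-west | 3.00 | 15 | 48 |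
| west | 0.250 | 9 | 32 |
| west | 0.500 | 15 | 49 |
| west | 1.33 | 22 | 61 |
| west | 3.00 | 20 | 69 |
| south | 0.417 | 11 | 31 |
| south | 1.00 | 14 | 42 |
| south | 2.00 | 16 | 54 |
| south | 3.00 | 14 | 55 |

(readings scatter by 1.5 percentage points)

1. share of isomer of the product in isomer of the product plus target at 0.80 s
2. share of isomer of the product in isomer of the product plus target at 2.5 min

- what is said of target includes crystals
- crystals is a solid; its amount is given per volume of the solution
- steps that have been proposed: substrate + partner <-> isomer of the product; target + free catalyst <-> isomer of the product + free catalyst; 2 free catalyst <-> resting dimer; crystals <-> target; free catalyst + impurity -> spent catalyst; substrate + partner <-> target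

I built the flask up one step at a time. With substrate + partner giving target as the sole step, the share was nil. The parallel step to the isomer uses the same pair, so both forward rates carried the same product c(substrate)·c(partner), and their ratio held whatever the recipe. The share was then a fixed number, which the pooled first samples read as 24.1%. I called it the split; as a selectivity factor it is 3.14 for target over isomer.

Next I added the interconversion of target and isomer on free catalyst, which could carry the share away from the split with time. But the late share lay 2 percentage points below the split, against a scatter of 1.5 points on each reading, so I kept the split. Impurity and resting dimer act on free catalyst, so they reached my number through that same interconversion.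

Last came the crystals, counted as target, which could lower the share. So I put the first answer back in. The flask's partner lay between the north-west and west charges, so with the split I expected between 9.56 mM and 13.5 mM of target. The south run, holding 16.5 mM, read 20.3%, so crystals may have lowered its share. The west run, holding 13.8 mM, read 22.5%, which lay 1.6 points below the split, against a scatter of 1.5 points on each reading. I could not place the saturation of target from these readings, and it might have lain inside my expected range. I therefore committed to 24.1% at 0.80 s and, less firmly, to the same share at 2.5 min, with the west reading as its low side.

The forecast gave 24% and 23%, reasoning that “A constant share means either parallel formation with slow isomerisation”. The flask gave 24.8% at 0.80 s and 24.9% at 2.5 min.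

    substrate + partner ⇌ isomer of the product (K = 73.0 M⁻¹, k = 0.260 M⁻¹ s⁻¹)
    target + free catalyst ⇌ isomer of the product + free catalyst, rate k2*[free catalyst]*[target] forward; the back reaction follows from the equilibrium constant (k = 110 M⁻¹ s⁻¹)
    2 free catalyst ⇌ resting dimer (K = 16000 M⁻¹, k = 400 M⁻¹ s⁻¹)
    crystals ⇌ target, rate k4*(cs4 - [target]) while solid is left; crystals form when [target] > cs4 (solubility = 12.0 mM, k = 0.580 s⁻¹)
    free catalyst + impurity → spent catalyst (k = 2.00 × 10⁵ M⁻¹ s⁻¹)
    substrate + partner ⇌ target (K = 220 M⁻¹, k = 0.790 M⁻¹ s⁻¹)

The forward step to target ran 3.0 times the step to isomer at the start and 3.0 times at 0.326 min, beside the 3.14 read from the runs, and the two equilibrium constants stand in the ratio 3.01. In the neighbour charged with 50 mM of substrate, the share stood at 24.8% at 0.80 s, beside the split, but at 2.50 min it read 18.8%, with target counting crystals at 20.0%.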